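**Plan**

1. Numbering used throughout: C1 (ketone), C2=C3 (3‑Me), cyclobutane C4–C5–C11–C10, C6 (CMe2), C7 (O‑senecioate), C8, C9 (O‑angelate), C10 (quaternary, Me). Ring B is C11–C1–C2–C3–C4–C5; the seven‑membered ring is C5–C6–C7–C8–C9–C10–C11.
2. Enabling feature: C4 is the γ‑carbon of the C1 enone and C10 is the α‑carbon of the C9 carbonyl. These two enol‑type donor carbons face each other across the C5–C11 bond of a cis‑fused six/seven bicycle, so the cyclobutane (and with it the bicyclo[3.1.1]heptenone and the quaternary C10) can be closed by oxidative C4–C10 coupling.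
3. Cuts: both ester C–O bonds; C7–O (back to a C7=C8 enone, which also leaves H‑10 as the only enolisable hydrogen of the C9 ketone); C4–C10; C1=O (allylic oxidation); C9–C10 and C10–CH3 (one‑carbon ring enlargement with methylation); C1–C11 and C4–C5 (Diels–Alder).
4. Forward order: ring B and the cis junction by Diels–Alder, six‑to‑seven ring enlargement, the two enones, the bis‑silyl dienol ether, the cyclobutane, then O7, O9 and the esters.
5. Stereochemistry: C5/C11 (cis and absolute) from the catalytic enantioselective cycloaddition; C4/C10 follow from that junction; C7 from a chiral copper catalyst; C9 from hydride delivery by O7 (7,9‑trans).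

Key step: step 6

Assumption: the catalyst antipodes written in steps 1 and 7 are those expected, by analogy with 2‑cyclohexenone and 2‑cycloheptenone, to give the configurations drawn; should either sense of induction be opposite, the mirror‑image catalyst is used with no other change.

**Route**

Step 1
Reactants: 1 4,4-dimethylcyclohex-2-en-1-one; 2 isoprene
Product: 3 cis-fused octalone (4aS,8aR)-4,4,6-trimethyl-3,4,4a,5,8,8a-hexahydronaphthalen-1(2H)-one
Conditions: 2 (5 equiv), (R)-B-(o-tolyl)diphenylprolinol oxazaborolidine·AlBr3 (10 mol %), CH2Cl2, −40 → −20 °C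
Reagents that add atoms: none
Why: Lewis-acid-catalysed enantioselective Diels–Alder reaction, in which suprafacial addition to the cyclic enone fixes the cis C5–C11 junction, the Lewis acid enforces the "para" orientation (C4 to C5, C1 to C11) and the chiral oxazaborolidine selects the enone face and so sets the absolute configuration of C5 and C11.

Step 2
Reactants: 3 cis-fused octalone; 4 dibromomethane; 5 iodomethane
Product: 8 5,11-cis-3,6,6,10-tetramethylbicyclo[5.4.0]undec-2-en-9-one (both C10 epimers), via lithium dibromomethylcarbinolate 6 (not isolated), via lithium enolate 7 (not isolated)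
Conditions: 4, LiTMP, THF, −78 °C; n-BuLi, −78 → 0 °C; 5, HMPA, −78 → 0 °C
Reagents that add atoms: none
Why: β-Oxido carbenoid ring enlargement followed by enolate alkylation, in which dibromomethyllithium adds to the C9 carbonyl, bromine–lithium exchange triggers a 1,2-shift of the more substituted α-carbon C11 with retention (cis junction kept) and the regiodefined C9=C10 enolate is C-methylated, the C10 configuration being irrelevant because it is erased in step 5.

Step 3
Reactants: 8 ring-enlarged ketone
Product: 10 5,11-cis-3,6,6,10-tetramethylbicyclo[5.4.0]undeca-2,7-dien-9-one, via trimethylsilyl enol ether 9 (not isolated)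
Conditions: LDA, Me3SiCl, THF, −78 °C; then Pd(OAc)2, MeCN, 25 °C
Reagents that add atoms: chlorotrimethylsilane, C[Si](C)(C)Cl (silyl group present in 9 only)
Why: Saegusa–Ito oxidation, in which kinetic deprotonation takes the less substituted α-methylene C8 and palladium diacetate converts the enol ether into the C7=C8 enone, after which H-10 is the only enolisable hydrogen next to C9.

Step 4
Reactants: 10 dienone
Product: 11 5,11-cis-3,6,6,10-tetramethylbicyclo[5.4.0]undeca-2,7-diene-1,9-dione
Conditions: t-BuOOH (70 % aq, 5 equiv), Rh2(cap)4 (dirhodium tetracaprolactamate, 1 mol %), ClCH2CH2Cl, 40 °C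
Reagents that add atoms: tert-butyl hydroperoxide, CC(C)(C)OO
Why: Radical allylic C–H oxidation, which, as in the conversion of 5-ene steroids into 7-ketones, should attack the methylene next to the CH terminus of the trisubstituted alkene (C1) rather than the one next to the fully substituted terminus (C4) and so give the 3-methyl enone without base that could epimerise C11.

Step 5
Reactants: 11 dienedione
Product: 12 1,9-bis(tert-butyldimethylsilyloxy)-3,6,6,10-tetramethyl-5,11-cis-bicyclo[5.4.0]undeca-1,3,7,9-tetraene
Conditions: t-BuMe2SiOTf (2.5 equiv), Et3N (4 equiv), CH2Cl2, −78 → 0 °C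
Reagents that add atoms: tert-butyldimethylsilyl triflate, CC(C)(C)[Si](C)(C)OS(=O)(=O)C(F)(F)F
Why: Soft enolisation (silyl triflate/amine), in which the C9 ketone can only lose H-10 and gives the cross-conjugated 2-silyloxy diene, while the β,β-disubstituted C1 enone should lose the accessible γ-hydrogen at C4 rather than the hindered ring-fusion H-11 and give the linear dienol ether, so that C11 keeps its configuration.

Step 6
Reactants: 12 bis-silyl dienol ether
Product: 13 longipina-2,7-diene-1,9-dione
Conditions: reticulated vitreous carbon anode, Pt cathode, undivided cell, constant current (2.2 F/mol), LiClO4 (0.1 M), 2,6-lutidine, MeOH/CH2Cl2 1:4, 5 mM, −20 °C; aqueous NaHCO3 work-up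
Reagents that add atoms: none
Why: Proposed new method: one-electron oxidation at the anode of a silyl dienol ether (the linear one in ring B is expected to be oxidised first) gives a radical cation whose terminus C4 is attacked by C10 of the neighbouring silyl enol ether in a 4-exo-trig closure of the cyclobutane C4–C5–C11–C10; the C9 oxocarbenium ion then loses its silyl group to methanol, and the 1-silyloxyallyl radical left in ring B is oxidised a second time and desilylated, which releases the C1 enone and the C9 enone. The closest known reaction types are the anodic coupling of enol ether radical cations with silyl enol ethers and the oxidative coupling of bis(silyl enol ethers), both established for five- to seven-membered rings but not for a four-membered one. The closure is expected to be reversible because the new bond belongs to a strained cyclobutylcarbinyl radical cation, and it is pulled forward by irreversible desilylation and by the second electron transfer, which only the closed form undergoes readily. C4 and C10 are both controlled by the cis C5–C11 junction: C10 hangs from C11 on one face of ring B and can reach C4 only on that face, and the seven-membered ring forces C9 anti and the methyl group syn to the enone bridge. The step needs γ (C4) rather than α (C2) attack and intra- rather than intermolecular coupling: attack at C2 would put the C1 oxocarbenium carbon into the four-membered ring (a bicyclic cyclobutanone) and lose conjugation, the larger terminal coefficient of the 1-silyloxy diene also favours C4, and high dilution suppresses dimerisation.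

Step 7
Reactants: 13 tricyclic dienedione
Product: 15 (7R)-7-hydroxylongipin-2-ene-1,9-dione, via 7-pinacolboryl ketone 14 (not isolated)
Conditions: B2pin2 (1.1 equiv), CuCl (5 mol %), NaOt-Bu (10 mol %), (R,Sp)-Josiphos (6 mol %), MeOH (2 equiv), THF, 0 °C; then H2O2, pH 7 buffer, 0 °C
Reagents that add atoms: bis(pinacolato)diboron, CC1(C)OB(OC1(C)C)B1OC(C)(C)C(C)(C)O1 (boryl group present in 14 only); hydrogen peroxide, OO
Why: Copper-catalysed asymmetric conjugate borylation followed by C–B oxidation with retention, in which the β-monosubstituted C7=C8–C9=O enone should react in preference to the β,β-disubstituted C1 enone and, because the two faces of C7 are nearly equivalent in the substrate, the chiral bisphosphine decides the C7 configuration (7R).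

Step 8
Reactants: 15 β-hydroxy ketone
Product: 16 (7R,9R)-9-hydroxy-7-(4-nitrobenzoyloxy)longipin-2-en-1-one
Conditions: 4-O2NC6H4CHO (5 equiv), SmI2 (0.3 equiv), THF, −10 °C
Reagents that add atoms: 4-nitrobenzaldehyde, O=Cc1ccc(cc1)[N+](=O)[O-]
Why: Evans–Tishchenko reduction, in which the samarium-bound hemiacetal formed at O7 delivers hydride intramolecularly to the C9 ketone on the face syn to O7, giving the 7,9-trans diol with O7 already differentiated as its 4-nitrobenzoate and leaving the C1 enone, which has no directing hydroxyl, untouched.

Step 9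
Reactants: 16 hydroxy nitrobenzoate; 17 angelic acid
Product: 19 (7R,9R)-9-angeloyloxy-7-(4-nitrobenzoyloxy)longipin-2-en-1-one, via angelic 2,4,6-trichlorobenzoic anhydride 18 (not isolated)
Conditions: 17, 2,4,6-Cl3C6H2COCl, Et3N, toluene, 25 °C; then 16, 80 °C
Reagents that add atoms: 2,4,6-trichlorobenzoyl chloride, ClC(=O)c1c(Cl)cc(Cl)cc1Cl (present in 18 only)
Why: Yamaguchi-type mixed-anhydride esterification run without a nucleophilic catalyst, conditions known to transfer the (Z)-2-methylbut-2-enoyl group to hindered secondary alcohols without Z-to-E isomerisation.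

Step 10
Reactants: 19 angelate nitrobenzoate
Product: 20 (7R,9R)-9-angeloyloxy-7-hydroxylongipin-2-en-1-one
Conditions: K2CO3 (0.2 equiv), MeOH, 0 °C
Reagents that add atoms: none
Why: Base-catalysed transesterification, in which the electron-poor 4-nitrobenzoate should be methanolysed much faster than the hindered, conjugated angelate.

Step 11
Reactants: 20 hydroxy angelate; 21 3-methylbut-2-enoyl chloride
Product: 22 CNP0277258.2, (7R,9R)-9-angeloyloxy-7-(3-methylbut-2-enoyloxy)longipin-2-en-1-one
Conditions: 21, pyridine, DMAP (cat.), CH2Cl2, 0 → 25 °C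
Reagents that add atoms: none
Why: Acylation of the remaining C7 hydroxyl with the acid chloride under pyridine/DMAP catalysis, the weak base avoiding deconjugation of the senecioyl group through its vinylketene.

**Compound list**

1 | 4,4-dimethylcyclohex-2-en-1-one | CC1(C)CCC(=O)C=C1 | starting material
2 | isoprene (2-methylbuta-1,3-diene) | C=CC(C)=C | starting material
3 | (4aS,8aR)-4,4,6-trimethyl-3,4,4a,5,8,8a-hexahydronaphthalen-1(2H)-one, cis-fused (C9 ketone, H-5 and H-11 cis) | O=C1CCC(C)(C)[C@H]2CC(C)=CC[C@H]21 | intermediate
4 | dibromomethane | BrCBr | starting material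
5 | iodomethane | CI | starting material
6 | lithium alkoxide of the dibromomethyl carbinol from 3 (carbinol configuration not controlled) | [Li+].[O-]C1(C(Br)Br)CCC(C)(C)[C@H]2CC(C)=CC[C@H]21 | intermediate (not isolated)
7 | lithium enolate of the ring-enlarged ketone (O on C9, C9=C10) | [Li+].[O-]C=1CCC(C)(C)[C@H]2CC(C)=CC[C@H]2C=1 | intermediate (not isolated)
8 | 5,11-cis-3,6,6,10-tetramethylbicyclo[5.4.0]undec-2-en-9-one (both C10 epimers) | O=C1CCC(C)(C)[C@H]2CC(C)=CC[C@H]2C1C | intermediate
9 | 9-trimethylsilyloxy-5,11-cis-3,6,6,10-tetramethylbicyclo[5.4.0]undeca-2,8-diene | C[Si](C)(C)OC1=CCC(C)(C)[C@H]2CC(C)=CC[C@H]2C1C | intermediate (not isolated)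
10 | 5,11-cis-3,6,6,10-tetramethylbicyclo[5.4.0]undeca-2,7-dien-9-one | O=C1C=CC(C)(C)[C@H]2CC(C)=CC[C@H]2C1C | intermediate
11 | 5,11-cis-3,6,6,10-tetramethylbicyclo[5.4.0]undeca-2,7-diene-1,9-dione | O=C1C=CC(C)(C)[C@H]2CC(C)=CC(=O)[C@H]2C1C | intermediate
12 | 1,9-bis(tert-butyldimethylsilyloxy)-3,6,6,10-tetramethyl-5,11-cis-bicyclo[5.4.0]undeca-1,3,7,9-tetraene | C1=CC(C)(C)[C@H]2C=C(C)C=C(O[Si](C)(C)C(C)(C)C)[C@H]2C(C)=C1O[Si](C)(C)C(C)(C)C | intermediate
13 | longipina-2,7-diene-1,9-dione (cyclobutane C4–C5–C11–C10; 10-Me syn to the C1–C3 bridge) | O=C1C=CC(C)(C)[C@@H]2[C@H]3C(=O)C=C(C)[C@@H]2[C@]31C | intermediate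
14 | 7-(pinacolboryl)longipin-2-ene-1,9-dione | O=C1C[C@@H](B4OC(C)(C)C(C)(C)O4)C(C)(C)[C@@H]2[C@H]3C(=O)C=C(C)[C@@H]2[C@]31C | intermediate (not isolated)
15 | (7R)-7-hydroxylongipin-2-ene-1,9-dione | O=C1C[C@@H](O)C(C)(C)[C@@H]2[C@H]3C(=O)C=C(C)[C@@H]2[C@]31C | intermediate
16 | (7R,9R)-9-hydroxy-7-(4-nitrobenzoyloxy)longipin-2-en-1-one (7,9-trans) | O[C@@H]1C[C@@H](OC(=O)c4ccc(cc4)[N+](=O)[O-])C(C)(C)[C@@H]2[C@H]3C(=O)C=C(C)[C@@H]2[C@]31C | intermediate
17 | angelic acid, (Z)-2-methylbut-2-enoic acid | C/C=C(/C)C(=O)O | starting material
18 | angelic 2,4,6-trichlorobenzoic anhydride | C/C=C(/C)C(=O)OC(=O)c1c(Cl)cc(Cl)cc1Cl | intermediate (not isolated)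
19 | (7R,9R)-9-angeloyloxy-7-(4-nitrobenzoyloxy)longipin-2-en-1-one | C/C=C(/C)C(=O)O[C@@H]1C[C@@H](OC(=O)c4ccc(cc4)[N+](=O)[O-])C(C)(C)[C@@H]2[C@H]3C(=O)C=C(C)[C@@H]2[C@]31C | intermediate
20 | (7R,9R)-9-angeloyloxy-7-hydroxylongipin-2-en-1-one | C/C=C(/C)C(=O)O[C@@H]1C[C@@H](O)C(C)(C)[C@@H]2[C@H]3C(=O)C=C(C)[C@@H]2[C@]31C | intermediate
21 | 3-methylbut-2-enoyl chloride (senecioyl chloride) | CC(C)=CC(=O)Cl | starting material
22 | CNP0277258.2, (7R,9R)-9-angeloyloxy-7-(3-methylbut-2-enoyloxy)longipin-2-en-1-one | C/C=C(/C)C(=O)O[C@@H]1C[C@@H](OC(=O)C=C(C)C)C(C)(C)[C@@H]2[C@H]3C(=O)C=C(C)[C@@H]2[C@]31C | target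

**Count and risks**

Total steps: 11. Longest linear sequence: 11 steps (1 → 22).

Step 6 (cyclobutane closure). What may go wrong is re-opening of the strained four-membered ring at the radical-cation or radical stage faster than the second oxidation, so that only desilylation back to 11 or intermolecular coupling is seen. The fallback sets out from 12 and returns at 13 by a polar route. N-Bromosuccinimide (1 equiv, THF, −78 °C) should brominate the more nucleophilic linear dienol ether at C4, from the face away from the seven-membered ring, to give the γ-bromo enone F1 with the C9 silyl dienol ether intact. Fluoride (Bu4NF, THF, −78 → 0 °C) then unmasks the C9 enolate, whose C10 displaces the allylic bromide with inversion (4-exo-tet). This is the classical intramolecular enolate alkylation used for bicyclo[3.1.1]heptanones.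

Step 2 (ring enlargement). What may go wrong is migration of the C8 methylene instead of the ring-fusion carbon C11, or enolisation of ketone 3 by the amide base with loss of material and erosion of the cis junction. The fallback sets out from 3 and returns at 8. The weakly basic 1-(methylseleno)ethyllithium (from 1,1-bis(methylseleno)ethane and n-BuLi, THF, −78 °C) adds to the carbonyl to give the β-hydroxy selenide F2. Activation of selenium with AgBF4 on Al2O3 (CH2Cl2, 25 °C) then induces the semipinacol ring enlargement, in which the more substituted carbon migrates and the C10 methyl is delivered directly.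

Step 1 (cycloaddition). What may go wrong is a cycloaddition too slow at the neopentylic β-carbon, so that isoprene polymerises or the Lewis acid epimerises the junction before useful conversion. The fallback sets out from 1 and returns at 3. Dehydrogenation with 2-iodoxybenzoic acid (DMSO, 70 °C) gives the cross-conjugated 4,4-dimethylcyclohexa-2,5-dien-1-one F3, a markedly better dienophile. Cycloaddition with isoprene under the same type of chiral Lewis-acid catalysis gives the cis-fused dienone adduct F4. Hydrogenation (H2, RhCl(PPh3)3, benzene, 25 °C) then saturates the disubstituted enone double bond in preference to the trisubstituted ring-B alkene.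

**Further compounds**

F1 | step 6 | 4-bromo-9-(tert-butyldimethylsilyloxy)-3,6,6,10-tetramethyl-5,11-cis-bicyclo[5.4.0]undeca-2,7,9-trien-1-one (Br trans to C10) | C1=CC(C)(C)[C@H]2[C@H](Br)C(C)=CC(=O)[C@H]2C(C)=C1O[Si](C)(C)C(C)(C)C
F2 | step 2 | β-hydroxy selenide, 1-[1-(methylseleno)ethyl] carbinol from 3 (new centres not controlled) | OC1(C(C)[Se]C)CCC(C)(C)[C@H]2CC(C)=CC[C@H]21
F3 | step 1 | 4,4-dimethylcyclohexa-2,5-dien-1-one | CC1(C)C=CC(=O)C=C1
F4 | step 1 | (4aS,8aR)-4,4,6-trimethyl-4a,5,8,8a-tetrahydronaphthalen-1(4H)-one, cis-fused | O=C1C=CC(C)(C)[C@H]2CC(C)=CC[C@H]21
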